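**Plan**

- Retrosynthetic cuts, in order: the three MOM ethers; the C3=C4 alkene of the pyran ring (ring-closing metathesis); the O1–C2 ether bond (Pd-catalysed tert-prenylation) and the C4a–C4 bond (allyl ether Claisen rearrangement, then alkene isomerisation); the C5–prenyl bond (aryllithium alkylation); the C6–CH2 bond of the propane linker (Negishi coupling).
- Ring A piece: 7-hydroxychroman-2-one supplies the three-carbon chain and keeps the two oxygens different; a prenyl ether Claisen rearrangement sets the 1,1-dimethylallyl group.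
- Ring B piece: 5-bromosalicylaldehyde is converted into a 4-bromo-5-iodocatechol with differentiated oxygens (MOM and allyl); iodine takes the chain, bromine the prenyl group.
- Forward order: both benzene rings are bought; the linker is joined first, ring B is then dressed (prenyl, propenyl, 1,1-dimethylallyl ether), and the pyran ring is closed last, before deprotection.
- Enabling feature: in the pyran ring, O1 sits on C8a ortho to C4a, C2 is quaternary (gem-dimethyl) and C3=C4 is an unsubstituted cis-styrenyl alkene. This is the junction of the vinyl CH of an O-(1,1-dimethylallyl) group and an aryl-bound CH, six atoms apart.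
- Stereochemistry: the target has no stereocentre; the cis geometry of C3=C4 is imposed by the six-membered ring.

Key step: step 15

Remark: 7-hydroxychroman-2-one and 5-bromosalicylaldehyde are taken as catalogue compounds.

**Route**

Step 1
Reactants: 1 7-hydroxychroman-2-one
Product: 2 7-(3-methylbut-2-enyloxy)chroman-2-one
Conditions: prenyl bromide, K2CO3, acetone, 56 °C
Reagents that add atoms: prenyl bromide (1-bromo-3-methylbut-2-ene), CC(C)=CCBr
Why: Williamson etherification of the only free phenol; the second ring A oxygen is masked in the lactone, which fixes the oxygen that later carries the rearranging group.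

Step 2
Reactants: 2 7-(3-methylbut-2-enyloxy)chroman-2-one
Product: 3 3-[2-hydroxy-4-(3-methylbut-2-enyloxy)phenyl]propan-1-ol
Conditions: LiAlH4, THF, 0 °C to rt; H2O work-up
Reagents that add atoms: none
Why: Hydride reduction of the aryl lactone to the primary alcohol frees the second phenol, while the aryl prenyl ether is inert to LiAlH4.

Step 3
Reactants: 3 3-[2-hydroxy-4-(3-methylbut-2-enyloxy)phenyl]propan-1-ol
Product: 4 4-(3-hydroxypropyl)-6-(2-methylbut-3-en-2-yl)benzene-1,3-diol
Conditions: N,N-diethylaniline, 190 °C (sealed tube)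
Reagents that add atoms: none
Why: Aromatic Claisen rearrangement ([3,3] shift, then tautomerisation) bonds the tertiary terminus of the prenyl unit to carbon; the ortho carbon para to the free hydroxyl is preferred over the one flanked by two oxygens (donor meta substituent and sterics), and the basic solvent suppresses acid-induced ether cleavage.

Step 4
Reactants: 4 4-(3-hydroxypropyl)-6-(2-methylbut-3-en-2-yl)benzene-1,3-diol
Product: 5 3-[2,4-bis(methoxymethoxy)-5-(2-methylbut-3-en-2-yl)phenyl]propan-1-ol
Conditions: NaH (2.05 equiv), MOMCl (2.05 equiv), DMF, 0 °C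
Reagents that add atoms: chloromethyl methyl ether (MOMCl), COCCl
Why: O-alkylation of phenoxides; two equivalents of NaH deprotonate only the two phenols, so the primary alcohol stays free.

Step 5
Reactants: 5 3-[2,4-bis(methoxymethoxy)-5-(2-methylbut-3-en-2-yl)phenyl]propan-1-ol
Product: 6 1-(3-iodopropyl)-2,4-bis(methoxymethoxy)-5-(2-methylbut-3-en-2-yl)benzene
Conditions: PPh3, imidazole, I2, CH2Cl2, 0 °C to rt
Reagents that add atoms: iodine, II
Why: Appel-type iodination of the primary alcohol under imidazole-buffered conditions that leave the MOM acetals and the vinyl group untouched.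

Step 6
Reactants: 7 5-bromo-2-hydroxybenzaldehyde (5-bromosalicylaldehyde)
Product: 8 5-bromo-2-(methoxymethoxy)benzaldehyde
Conditions: MOMCl, i-Pr2NEt, CH2Cl2, 0 °C to rt
Reagents that add atoms: chloromethyl methyl ether (MOMCl), COCCl
Why: Acetal protection of the phenol; this oxygen, para to bromine, becomes the free C8 hydroxyl of the target.

Step 7
Reactants: 8 5-bromo-2-(methoxymethoxy)benzaldehyde
Product: 10 5-bromo-2-(methoxymethoxy)phenol, via 5-bromo-2-(methoxymethoxy)phenyl formate 9 (not isolated)
Conditions: mCPBA, CH2Cl2, rt; then K2CO3 (cat.), MeOH, rt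
Reagents that add atoms: 3-chloroperoxybenzoic acid (mCPBA), O=C(OO)c1cccc(Cl)c1
Why: Baeyer–Villiger (Dakin-type) oxidation in which the electron-rich ortho-alkoxyaryl group migrates, followed by methanolysis of the formate; it gives a catechol whose two oxygens are already differentiated.

Step 8
Reactants: 10 5-bromo-2-(methoxymethoxy)phenol
Product: 11 5-bromo-4-iodo-2-(methoxymethoxy)phenol
Conditions: NIS, MeCN, 0 °C to rt, dark
Reagents that add atoms: N-iodosuccinimide, O=C1CCC(=O)N1I
Why: Electrophilic aromatic iodination directed para by the free phenol (the ortho site lies between OH and Br); iodine lands para to the future pyran oxygen and next to bromine.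

Step 9
Reactants: 11 5-bromo-4-iodo-2-(methoxymethoxy)phenol
Product: 12 1-bromo-2-iodo-4-(methoxymethoxy)-5-(prop-2-enyloxy)benzene
Conditions: allyl bromide, K2CO3, DMF, rt
Reagents that add atoms: allyl bromide, C=CCBr
Why: Williamson etherification; the allyl group protects the phenol through the organometallic steps and later delivers the C4 carbon by rearrangement.

Step 10
Reactants: 6 1-(3-iodopropyl)-2,4-bis(methoxymethoxy)-5-(2-methylbut-3-en-2-yl)benzene; 12 1-bromo-2-iodo-4-(methoxymethoxy)-5-(prop-2-enyloxy)benzene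
Product: 14 1-bromo-2-{3-[2,4-bis(methoxymethoxy)-5-(2-methylbut-3-en-2-yl)phenyl]propyl}-4-(methoxymethoxy)-5-(prop-2-enyloxy)benzene, via alkylzinc iodide 13 (not isolated)
Conditions: 6, Zn dust, I2 (5 mol%), DMA, 40 °C; then 12, PdCl2(dppf) (3 mol%), THF, rt
Reagents that add atoms: none
Why: Zinc insertion into the primary alkyl iodide, then Negishi sp3–sp2 coupling; at rt oxidative addition occurs at C–I far faster than at C–Br or the allyl ether C–O, and the dppf ligand disfavours beta-hydride elimination.

Step 11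
Reactants: 14 1-bromo-2-{3-[2,4-bis(methoxymethoxy)-5-(2-methylbut-3-en-2-yl)phenyl]propyl}-4-(methoxymethoxy)-5-(prop-2-enyloxy)benzene
Product: 16 1-{3-[2,4-bis(methoxymethoxy)-5-(2-methylbut-3-en-2-yl)phenyl]propyl}-5-(methoxymethoxy)-2-(3-methylbut-2-enyl)-4-(prop-2-enyloxy)benzene, via aryllithium 15 (not isolated)
Conditions: n-BuLi (1.05 equiv), THF, −78 °C; then CuBr·SMe2 (10 mol%), prenyl bromide, −78 to 0 °C
Reagents that add atoms: prenyl bromide (1-bromo-3-methylbut-2-ene), CC(C)=CCBr
Why: Bromine–lithium exchange outruns ortho-lithiation and attack on the allyl ether at −78 °C, and copper-catalysed allylic substitution at the unhindered primary carbon (SN2 mode) gives the linear prenyl arene.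

Step 12
Reactants: 16 1-{3-[2,4-bis(methoxymethoxy)-5-(2-methylbut-3-en-2-yl)phenyl]propyl}-5-(methoxymethoxy)-2-(3-methylbut-2-enyl)-4-(prop-2-enyloxy)benzene
Product: 17 4-{3-[2,4-bis(methoxymethoxy)-5-(2-methylbut-3-en-2-yl)phenyl]propyl}-6-(methoxymethoxy)-3-(3-methylbut-2-enyl)-2-(prop-2-enyl)phenol
Conditions: N,N-diethylaniline, 190 °C
Reagents that add atoms: none
Why: Aromatic Claisen rearrangement; one ortho carbon carries the MOM ether, so the allyl group can only migrate to the free carbon between the phenol and the prenyl group, the future C4a.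

Step 13
Reactants: 17 4-{3-[2,4-bis(methoxymethoxy)-5-(2-methylbut-3-en-2-yl)phenyl]propyl}-6-(methoxymethoxy)-3-(3-methylbut-2-enyl)-2-(prop-2-enyl)phenol
Product: 18 4-{3-[2,4-bis(methoxymethoxy)-5-(2-methylbut-3-en-2-yl)phenyl]propyl}-6-(methoxymethoxy)-3-(3-methylbut-2-enyl)-2-[(E)-prop-1-enyl]phenol
Conditions: [RuClH(CO)(PPh3)3] (5 mol%), toluene, 80 °C
Reagents that add atoms: none
Why: Ruthenium hydride-catalysed alkene isomerisation (insertion, beta-hydride elimination) moves the terminal alkene into conjugation as the thermodynamic (E)-isomer; the trisubstituted prenyl alkene reacts far more slowly and the ring A vinyl has no allylic hydrogen.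

Step 14
Reactants: 18 4-{3-[2,4-bis(methoxymethoxy)-5-(2-methylbut-3-en-2-yl)phenyl]propyl}-6-(methoxymethoxy)-3-(3-methylbut-2-enyl)-2-[(E)-prop-1-enyl]phenol
Product: 19 1-{3-[2,4-bis(methoxymethoxy)-5-(2-methylbut-3-en-2-yl)phenyl]propyl}-5-(methoxymethoxy)-4-(2-methylbut-3-en-2-yloxy)-2-(3-methylbut-2-enyl)-3-[(E)-prop-1-enyl]benzene
Conditions: methyl 2-methylbut-3-en-2-yl carbonate, Pd(PPh3)4 (5 mol%), THF, 0 °C
Reagents that add atoms: methyl 2-methylbut-3-en-2-yl carbonate, COC(=O)OC(C)(C)C=C
Why: Tsuji–Trost O-allylation; zerovalent palladium ionises the tertiary carbonate with loss of CO2, the methoxide formed deprotonates the phenol, and the phenoxide attacks the more substituted terminus of the 1,1-dimethylallyl palladium complex under kinetic control at 0 °C to give the tertiary ether.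

Step 15
Reactants: 19 1-{3-[2,4-bis(methoxymethoxy)-5-(2-methylbut-3-en-2-yl)phenyl]propyl}-5-(methoxymethoxy)-4-(2-methylbut-3-en-2-yloxy)-2-(3-methylbut-2-enyl)-3-[(E)-prop-1-enyl]benzene
Product: 20 6-{3-[2,4-bis(methoxymethoxy)-5-(2-methylbut-3-en-2-yl)phenyl]propyl}-8-(methoxymethoxy)-2,2-dimethyl-5-(3-methylbut-2-enyl)-2H-chromene
Conditions: second-generation Grubbs catalyst RuCl2(=CHPh)(PCy3)(H2IMes) (5 mol%), CH2Cl2 (0.005 M), 40 °C
Reagents that add atoms: none
Why: Ring-closing olefin metathesis: the ruthenium alkylidene loads on the terminal vinyl of the O-bound 1,1-dimethylallyl group, undergoes [2+2] cycloaddition with the (E)-propenyl group on the neighbouring ring carbon, and cycloreversion forms the C3=C4 bond while the ethylidene fragment leaves as propene. The closest known reaction type is the RCM of 2-vinyl- or 2-propenylaryl 1,1-dimethylallyl ethers to 2,2-dimethyl-2H-chromenes. The pyran ring closes as a six-membered ring with an endocyclic alkene, helped by the gem-dimethyl (Thorpe–Ingold) effect and the fixed ortho relationship of C4a and C8a. No stereocentre is formed and the cis geometry of C3=C4 is imposed by the ring. The step needs chemoselectivity among five alkenes: only the ether vinyl and the propenyl group lie six atoms apart, the ring A vinyl is neopentylic and remote so it can only exchange alkylidene reversibly, and the prenyl alkene is trisubstituted so closure onto it (five-membered ring, loss of 2-methylpropene) should be slower than closure onto the monosubstituted ether vinyl. High dilution suppresses cross metathesis.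

Step 16
Reactants: 20 6-{3-[2,4-bis(methoxymethoxy)-5-(2-methylbut-3-en-2-yl)phenyl]propyl}-8-(methoxymethoxy)-2,2-dimethyl-5-(3-methylbut-2-enyl)-2H-chromene
Product: 21 Kazinol K, 4-{3-[8-hydroxy-2,2-dimethyl-5-(3-methylbut-2-enyl)-2H-chromen-6-yl]propyl}-6-(2-methylbut-3-en-2-yl)benzene-1,3-diol
Conditions: HCl (3 M aq.), MeOH, 40 °C
Reagents that add atoms: none
Why: Acid-catalysed acetal exchange removes the three aryl MOM ethers as dimethoxymethane; dilute acid at mild temperature is expected to spare the chromene, the prenyl group and the ortho-(1,1-dimethylallyl)phenol.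

**Compound list**

1 | 7-hydroxychroman-2-one | O=C1CCc2ccc(O)cc2O1 | starting material
2 | 7-(3-methylbut-2-enyloxy)chroman-2-one | O=C1CCc2ccc(OCC=C(C)C)cc2O1 | intermediate
3 | 3-[2-hydroxy-4-(3-methylbut-2-enyloxy)phenyl]propan-1-ol | OCCCc1ccc(OCC=C(C)C)cc1O | intermediate
4 | 4-(3-hydroxypropyl)-6-(2-methylbut-3-en-2-yl)benzene-1,3-diol | OCCCc1cc(C(C)(C)C=C)c(O)cc1O | intermediate
5 | 3-[2,4-bis(methoxymethoxy)-5-(2-methylbut-3-en-2-yl)phenyl]propan-1-ol | OCCCc1cc(C(C)(C)C=C)c(OCOC)cc1OCOC | intermediate
6 | 1-(3-iodopropyl)-2,4-bis(methoxymethoxy)-5-(2-methylbut-3-en-2-yl)benzene | ICCCc1cc(C(C)(C)C=C)c(OCOC)cc1OCOC | intermediate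
7 | 5-bromo-2-hydroxybenzaldehyde | O=Cc1cc(Br)ccc1O | starting material
8 | 5-bromo-2-(methoxymethoxy)benzaldehyde | O=Cc1cc(Br)ccc1OCOC | intermediate
9 | 5-bromo-2-(methoxymethoxy)phenyl formate | O=COc1cc(Br)ccc1OCOC | intermediate
10 | 5-bromo-2-(methoxymethoxy)phenol | Oc1cc(Br)ccc1OCOC | intermediate
11 | 5-bromo-4-iodo-2-(methoxymethoxy)phenol | Oc1cc(Br)c(I)cc1OCOC | intermediate
12 | 1-bromo-2-iodo-4-(methoxymethoxy)-5-(prop-2-enyloxy)benzene | C=CCOc1cc(Br)c(I)cc1OCOC | intermediate
13 | {3-[2,4-bis(methoxymethoxy)-5-(2-methylbut-3-en-2-yl)phenyl]propyl}zinc iodide | I[Zn]CCCc1cc(C(C)(C)C=C)c(OCOC)cc1OCOC | intermediate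
14 | 1-bromo-2-{3-[2,4-bis(methoxymethoxy)-5-(2-methylbut-3-en-2-yl)phenyl]propyl}-4-(methoxymethoxy)-5-(prop-2-enyloxy)benzene | C=CCOc1cc(Br)c(CCCc2cc(C(C)(C)C=C)c(OCOC)cc2OCOC)cc1OCOC | intermediate
15 | aryllithium of 14 (Li in place of Br) | C=CCOc1cc([Li])c(CCCc2cc(C(C)(C)C=C)c(OCOC)cc2OCOC)cc1OCOC | intermediate
16 | 1-{3-[2,4-bis(methoxymethoxy)-5-(2-methylbut-3-en-2-yl)phenyl]propyl}-5-(methoxymethoxy)-2-(3-methylbut-2-enyl)-4-(prop-2-enyloxy)benzene | C=CCOc1cc(CC=C(C)C)c(CCCc2cc(C(C)(C)C=C)c(OCOC)cc2OCOC)cc1OCOC | intermediate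
17 | 4-{3-[2,4-bis(methoxymethoxy)-5-(2-methylbut-3-en-2-yl)phenyl]propyl}-6-(methoxymethoxy)-3-(3-methylbut-2-enyl)-2-(prop-2-enyl)phenol | C=CCc1c(O)c(OCOC)cc(CCCc2cc(C(C)(C)C=C)c(OCOC)cc2OCOC)c1CC=C(C)C | intermediate
18 | 4-{3-[2,4-bis(methoxymethoxy)-5-(2-methylbut-3-en-2-yl)phenyl]propyl}-6-(methoxymethoxy)-3-(3-methylbut-2-enyl)-2-[(E)-prop-1-enyl]phenol | C/C=C/c1c(O)c(OCOC)cc(CCCc2cc(C(C)(C)C=C)c(OCOC)cc2OCOC)c1CC=C(C)C | intermediate
19 | 1-{3-[2,4-bis(methoxymethoxy)-5-(2-methylbut-3-en-2-yl)phenyl]propyl}-5-(methoxymethoxy)-4-(2-methylbut-3-en-2-yloxy)-2-(3-methylbut-2-enyl)-3-[(E)-prop-1-enyl]benzene | C/C=C/c1c(OC(C)(C)C=C)c(OCOC)cc(CCCc2cc(C(C)(C)C=C)c(OCOC)cc2OCOC)c1CC=C(C)C | intermediate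
20 | 6-{3-[2,4-bis(methoxymethoxy)-5-(2-methylbut-3-en-2-yl)phenyl]propyl}-8-(methoxymethoxy)-2,2-dimethyl-5-(3-methylbut-2-enyl)-2H-chromene | C=CC(C)(C)c1cc(CCCc2cc(OCOC)c3c(c2CC=C(C)C)C=CC(C)(C)O3)c(OCOC)cc1OCOC | intermediate
21 | Kazinol K | C=CC(C)(C)c1cc(CCCc2cc(O)c3c(c2CC=C(C)C)C=CC(C)(C)O3)c(O)cc1O | target

**Summary**

Total step count: 16. Longest linear sequence: 12 steps (1 to 6 in steps 1–5, then steps 10–16).

Steps most likely to fail:

1. Step 15. A ruthenium benzylidene formed at the propenyl carbon may close onto the neighbouring prenyl alkene (five-membered ring, loss of 2-methylpropene) in competition with the six-membered closure, and the catalyst may rest unproductively on the ring A vinyl. Fallback: close the pyran before the prenyl group exists. The route sets out from 14: Claisen rearrangement (N,N-diethylaniline, 190 °C) gives the bromo allylphenol F1; isomerisation with [RuClH(CO)(PPh3)3] gives the bromo propenylphenol F2; tert-prenylation with methyl 2-methylbut-3-en-2-yl carbonate and Pd(PPh3)4 at 0 °C, where zerovalent palladium does not insert into the hindered electron-rich aryl bromide, gives the bromo diene ether F3; RCM with the second-generation Grubbs catalyst, now with no prenyl group next to the styrene, gives the 5-bromochromene F4. Bromine–lithium exchange (n-BuLi, −78 °C) and copper-catalysed reaction with prenyl bromide then return to 20.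

2. Step 3. The tertiary terminus may bond to the carbon between the two oxygens, and at 190 °C the first-formed ortho-(1,1-dimethylallyl)phenol may rearrange further (abnormal Claisen) or cyclise onto the phenol. Fallback: install the group by a regiodefined cross-coupling. The route sets out from 1: LiAlH4 reduction gives the triol F5; NaH and MOMCl give the bis-MOM alcohol F6; NBS in MeCN brominates the only unhindered activated position (para to one ether, ortho to the other) to give the aryl bromide F7. A ligand-controlled, branch-selective Suzuki–Miyaura coupling with prenylboronic acid pinacol ester ([(C3H5)PdCl]2, the dialkylbiarylphosphine known to favour the branched product, K3PO4, THF/H2O) joins the tertiary carbon to the ring and returns to 5.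

3. Step 14. The doubly ortho-substituted phenoxide may attack the palladium allyl complex slowly or at the primary terminus (linear prenyl ether), or the first-formed tertiary ether may re-ionise and equilibrate. Fallback: build the ether by copper-catalysed propargylic substitution and semi-reduction. The route sets out from 18: 2-methylbut-3-yn-2-yl trifluoroacetate, CuCl2 (cat.), DBU, MeCN, 0 °C gives the 1,1-dimethylpropargyl ether F8. Semi-hydrogenation (H2, Lindlar catalyst Pd/CaCO3 poisoned with Pb(OAc)2, quinoline, EtOAc, stopped after one equivalent) reduces the alkyne faster than any alkene and returns to 19.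

**Further compounds**

F1 | step 15 | 3-bromo-4-{3-[2,4-bis(methoxymethoxy)-5-(2-methylbut-3-en-2-yl)phenyl]propyl}-6-(methoxymethoxy)-2-(prop-2-enyl)phenol | C=CCc1c(O)c(OCOC)cc(CCCc2cc(C(C)(C)C=C)c(OCOC)cc2OCOC)c1Br
F2 | step 15 | 3-bromo-4-{3-[2,4-bis(methoxymethoxy)-5-(2-methylbut-3-en-2-yl)phenyl]propyl}-6-(methoxymethoxy)-2-[(E)-prop-1-enyl]phenol | C/C=C/c1c(O)c(OCOC)cc(CCCc2cc(C(C)(C)C=C)c(OCOC)cc2OCOC)c1Br
F3 | step 15 | 2-bromo-1-{3-[2,4-bis(methoxymethoxy)-5-(2-methylbut-3-en-2-yl)phenyl]propyl}-5-(methoxymethoxy)-4-(2-methylbut-3-en-2-yloxy)-3-[(E)-prop-1-enyl]benzene | C/C=C/c1c(OC(C)(C)C=C)c(OCOC)cc(CCCc2cc(C(C)(C)C=C)c(OCOC)cc2OCOC)c1Br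
F4 | step 15 | 5-bromo-6-{3-[2,4-bis(methoxymethoxy)-5-(2-methylbut-3-en-2-yl)phenyl]propyl}-8-(methoxymethoxy)-2,2-dimethyl-2H-chromene | C=CC(C)(C)c1cc(CCCc2cc(OCOC)c3c(c2Br)C=CC(C)(C)O3)c(OCOC)cc1OCOC
F5 | step 3 | 4-(3-hydroxypropyl)benzene-1,3-diol | OCCCc1ccc(O)cc1O
F6 | step 3 | 3-[2,4-bis(methoxymethoxy)phenyl]propan-1-ol | OCCCc1ccc(OCOC)cc1OCOC
F7 | step 3 | 3-[5-bromo-2,4-bis(methoxymethoxy)phenyl]propan-1-ol | OCCCc1cc(Br)c(OCOC)cc1OCOC
F8 | step 14 | 1-{3-[2,4-bis(methoxymethoxy)-5-(2-methylbut-3-en-2-yl)phenyl]propyl}-5-(methoxymethoxy)-4-(2-methylbut-3-yn-2-yloxy)-2-(3-methylbut-2-enyl)-3-[(E)-prop-1-enyl]benzene | C/C=C/c1c(OC(C)(C)C#C)c(OCOC)cc(CCCc2cc(C(C)(C)C=C)c(OCOC)cc2OCOC)c1CC=C(C)C
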